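Everything rests on cutting ring B, not the diaryl ether: C1'–C6' and C2'–C3' are disconnected. The key step exploits the vicinal oxygen pair of ring B, C1'(OAr)–C2'(OH). This pair maps onto the two carbons of an O-aryl glycolic acid. C3'–C6', with the C4' methyl and the C6' carbonyl carbon, map onto a 4-methyl-2-pyrone-6-carboxylate. One inverse-demand cycloaddition, followed in the same flask by loss of CO2 and Me3SiOH, builds the whole aromatic ring on an ether oxygen installed earlier by a simple alkylation. The precursor is the persilylated ring-A diacid: a 2-aryloxy-1,1-bis(silyloxy)ethene carrying a silyl benzoate and the finished (R)-benzylic methyl ether.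

Key step: step 11

Remarks on the chemistry
- Locants: ring A is the benzoic acid ring (C1 CO2H, C2 OMe, C3 side chain, C6 O-aryl). Ring B is C1' (OAr), C2' (OH), C4' (Me), C6' (CHO). The target string reads as (R) at the benzylic carbon (OMe > aryl > CH2 > H).
- The benzylic C–O bond is ortho to the C2 methoxy group and para to the C6 oxygen, so it can ionise. From step 4 on, no Lewis acid and no strong Brønsted acid is used, and every acidification is cold and stops at pH 3.
- An aryloxyacetic ester beside a benzoic ester closes to a benzofuranone with hydride, alkoxide or amide bases. Only carbonate or Ag2O is used while both esters are present. The enolate is made only when both carboxyl groups are lithium carboxylates.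
- Each aromatisation releases one silanol, which would protonate a second molecule of the ketene acetal. N,O-bis(trimethylsilyl)acetamide (BSA) is therefore added as a silanol trap, and the cheap pyrone, not the chiral partner, is used in excess.
- The lactone carbonyl on C3 and the ester on C6 polarise the pyrone diene in opposite senses. The orientation is therefore argued from the ring oxygen, the C4 methyl group and sterics (see step 11), and it is treated as the main risk.
- Assumption: 3-bromo-2-fluoro-5-methylbenzaldehyde, needed only in one fallback, is taken as purchasable.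

Step 1
Reactants: 1 methyl 2,6-dihydroxybenzoate; 2 3-methylbutanoyl chloride
Product: 3 methyl 2,6-dihydroxy-3-(3-methylbutanoyl)benzoate
Conditions: AlCl3 (3.5 equiv), ClCH2CH2Cl, 0 to 60 °C; ice/1 M HCl
Reagents that add atoms: none
Why: Friedel–Crafts acylation (possibly via O-acylation and Fries shift), in which C3 is ortho to one hydroxyl and para to the other while C4 is meta to both, C3 and C5 are equivalent by symmetry, and the chelated, deactivated aryl ketone resists a second acylation.

Step 2
Reactants: 3 methyl 2,6-dihydroxy-3-(3-methylbutanoyl)benzoate; 4 methyl bromoacetate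
Product: 5 methyl 2-hydroxy-6-(2-methoxy-2-oxoethoxy)-3-(3-methylbutanoyl)benzoate
Conditions: K2CO3 (1.1 equiv), acetone, reflux
Reagents that add atoms: none
Why: Williamson ether synthesis in which the C6 hydroxyl, para to the ketone and open on one side, is the more acidic and accessible one, whereas the C2 hydroxyl is wedged between two carbonyl groups and hydrogen-bonded to the ketone; carbonate is too weak to start a Dieckmann closure.

Step 3
Reactants: 5 methyl 2-hydroxy-6-(2-methoxy-2-oxoethoxy)-3-(3-methylbutanoyl)benzoate
Product: 6 methyl 2-methoxy-6-(2-methoxy-2-oxoethoxy)-3-(3-methylbutanoyl)benzoate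
Conditions: MeI (3 equiv), K2CO3 (2 equiv), DMF, 40 °C
Reagents that add atoms: iodomethane, CI
Why: Williamson O-methylation of the remaining chelated phenol, pushed by excess MeI in a dipolar aprotic solvent but still under carbonate conditions that leave the aryloxyacetate CH2 un-enolised.

Step 4
Reactants: 6 methyl 2-methoxy-6-(2-methoxy-2-oxoethoxy)-3-(3-methylbutanoyl)benzoate
Product: 7 methyl 3-[(1R)-1-hydroxy-3-methylbutyl]-2-methoxy-6-(2-methoxy-2-oxoethoxy)benzoate
Conditions: RuCl[(R,R)-TsDPEN](p-cymene) (1 mol %), HCO2H/Et3N (5:2), EtOAc, 35 °C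
Reagents that add atoms: none
Why: Noyori-type asymmetric transfer hydrogenation, in which hydride and proton pass through the six-membered outer-sphere transition state with the aryl ring under the η6-arene (CH/π contact) and the isobutyl chain pointing away, so the (R,R)-catalyst should give the (R)-alcohol as it does with simple aryl alkyl ketones; loss of CO2 makes the reduction irreversible and the esters are untouched.

Step 5
Reactants: 7 methyl 3-[(1R)-1-hydroxy-3-methylbutyl]-2-methoxy-6-(2-methoxy-2-oxoethoxy)benzoate
Product: 8 methyl 2-methoxy-3-[(1R)-1-methoxy-3-methylbutyl]-6-(2-methoxy-2-oxoethoxy)benzoate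
Conditions: MeI (excess), Ag2O (3 equiv), 4 Å MS, MeCN, 40 °C, dark
Reagents that add atoms: iodomethane, CI
Why: Purdie methylation, an O-alkylation that never breaks the C–O bond of the stereocentre (retention), chosen because hydride or alkoxide bases would close the aryloxyacetate onto the neighbouring ester and because oxonium or triflate reagents could ionise this ortho,para-dioxygenated benzylic position.

Step 6
Reactants: 8 methyl 2-methoxy-3-[(1R)-1-methoxy-3-methylbutyl]-6-(2-methoxy-2-oxoethoxy)benzoate
Product: 9 6-(carboxymethoxy)-2-methoxy-3-[(1R)-1-methoxy-3-methylbutyl]benzoic acid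
Conditions: KOH (10 equiv), DMSO/H2O (3:1), rt then 95 °C, N2; cold 1 M HCl to pH 3
Reagents that add atoms: potassium hydroxide (hydroxide oxygen), [K+].[OH-]
Why: Saponification in which the acetate ester falls at room temperature, before any enolate chemistry, and poorly solvated hydroxide in hot aqueous DMSO then opens the di-ortho-substituted benzoate; aryl ethers, the benzylic ether and the non-acidic stereocentre tolerate the forcing conditions.

Step 7
Reactants: 9 6-(carboxymethoxy)-2-methoxy-3-[(1R)-1-methoxy-3-methylbutyl]benzoic acid
Product: 11 trimethylsilyl 6-{[2,2-bis(trimethylsilyloxy)ethenyl]oxy}-2-methoxy-3-[(1R)-1-methoxy-3-methylbutyl]benzoate, via trilithium enediolate benzoate 10 (not isolated)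
Conditions: LiN(iPr)2 (3.4 equiv), THF, −78 to 0 °C; Me3SiCl (4.5 equiv), −78 °C to rt; evaporation, pentane, filtration under Ar; used crude
Reagents that add atoms: chlorotrimethylsilane, C[Si](C)(C)Cl; lithium diisopropylamide (lithium of 10 only), CC(C)[N-]C(C)C.[Li+]
Why: Enediolate formation from a carboxylic acid and O,O-silylation to the ketene bis(trimethylsilyl) acetal, as known for alkoxy- and silyloxyacetic acids; the ring-A carboxyl is a lithium carboxylate at the moment of enolisation and cannot act as a Dieckmann acceptor, and two identical silyloxy groups leave no alkene geometry to control.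

Step 8
Reactants: 12 ethyl 3-methylbut-2-enoate; 13 diethyl oxalate
Product: 14 potassium enolate of diethyl 4-methyl-2-oxohex-4-enedioate
Conditions: KOEt (1.05 equiv), Et2O/EtOH, 0 °C to rt; filtration of the salt
Reagents that add atoms: potassium ethoxide, CC[O-].[K+]
Why: Vinylogous (γ-selective) Claisen condensation, in which ethoxide deprotonates a γ-methyl group reversibly and the oxalylated product is drained from the equilibria as its insoluble, fully conjugated potassium enolate.

Step 9
Reactants: 14 potassium enolate of diethyl 4-methyl-2-oxohex-4-enedioate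
Product: 15 4-methyl-2-oxo-2H-pyran-6-carboxylic acid
Conditions: conc. HCl, reflux
Reagents that add atoms: water, O
Why: Acid-mediated alkene equilibration through the keto tautomer, enol lactonisation onto the distal ester and hydrolysis of the remaining ester, the classical passage from oxalyl enoates to 2-pyrone-6-carboxylic acids.

Step 10
Reactants: 15 4-methyl-2-oxo-2H-pyran-6-carboxylic acid
Product: 16 methyl 4-methyl-2-oxo-2H-pyran-6-carboxylate
Conditions: MeOH, H2SO4 (cat.), reflux
Reagents that add atoms: methanol, CO
Why: Fischer esterification, which 2-pyrone carboxylic acids tolerate because the ring is a conjugated, partly aromatic lactone.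

Step 11
Reactants: 11 trimethylsilyl 6-{[2,2-bis(trimethylsilyloxy)ethenyl]oxy}-2-methoxy-3-[(1R)-1-methoxy-3-methylbutyl]benzoate; 16 methyl 4-methyl-2-oxo-2H-pyran-6-carboxylate
Product: 20 6-[2-hydroxy-6-(methoxycarbonyl)-4-methylphenoxy]-2-methoxy-3-[(1R)-1-methoxy-3-methylbutyl]benzoic acid, via bridged lactone cycloadduct 17 (not isolated), via cyclohexadiene acetal 18 (not isolated), via bis-silylated diaryl ether 19 (not isolated)
Conditions: 11 (limiting), 16 (1.5 equiv), BSA (2 equiv), toluene, 110–130 °C, sealed tube, Ar; then THF/aq. citric acid, rt; NaHCO3 extraction, re-acidification to pH 3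
Reagents that add atoms: none
Why: The electron-rich C=C of 11, most nucleophilic at its CH(OAr) carbon, adds across C3 and C6 of the electron-poor pyrone 16 in a concerted but strongly asynchronous inverse-electron-demand Diels–Alder reaction in which C1'–C6' leads and C2'–C3' follows, giving bridged lactone 17; retro-Diels–Alder loss of CO2 gives diene 18, 1,2-elimination of Me3SiOH (H from C1', OSiMe3 from C2') gives arene 19, and the mildly acidic work-up removes its two silyl groups. The closest known chemistry is the catechol annulation of carbomethoxy-2-pyrones with 1,1,2-trialkoxyethenes, and the bis-silyl variant is chosen so that whichever acetal oxygen leaves, the survivor is unmasked as the free C2' phenol. Ring B is closed by an intermolecular (4+2) cycloaddition, four carbons (C3'–C6') coming from the pyrone and two (C1', C2') from the ketene acetal, and it becomes aromatic through the two extrusions. The sp3 centres of 17 and 18 form without control and are all erased on aromatisation, while the (R)-benzylic centre is a spectator kept safe by the neutral medium free of Lewis acid. Regioselectivity is the one selectivity needed: attack at C6, the usual electrophilic site of 2-pyrones, spreads the developing negative charge over C5, C3 and the lactone carbonyl, whereas attack at C3 would place it on the methyl-bearing C4 and the oxygen-bearing C6, and the reverse orientation would also have to join the fully substituted acetal carbon to the fully substituted C6. The aryloxy group cannot be eliminated because its neighbour C2' carries no hydrogen, and BSA removes the silanol before it can protonate unreacted 11.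

Step 12
Reactants: 20 6-[2-hydroxy-6-(methoxycarbonyl)-4-methylphenoxy]-2-methoxy-3-[(1R)-1-methoxy-3-methylbutyl]benzoic acid
Product: 21 6-[2-hydroxy-6-(hydroxymethyl)-4-methylphenoxy]-2-methoxy-3-[(1R)-1-methoxy-3-methylbutyl]benzoic acid
Conditions: LiBH4 (6 equiv), THF/MeOH, 0 to 50 °C; aq. NH4Cl, cold 1 M HCl to pH 3
Reagents that add atoms: none
Why: Chemoselective borohydride reduction of an ester, in which acid and phenol are first deprotonated to a lithium carboxylate (di-ortho-substituted as well) and a phenoxide that LiBH4 does not reduce, so only the ring-B methyl ester becomes the primary alcohol.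

Step 13
Reactants: 21 6-[2-hydroxy-6-(hydroxymethyl)-4-methylphenoxy]-2-methoxy-3-[(1R)-1-methoxy-3-methylbutyl]benzoic acid
Product: 22 6-(2-formyl-6-hydroxy-4-methylphenoxy)-2-methoxy-3-[(1R)-1-methoxy-3-methylbutyl]benzoic acid (CNP0328949.1)
Conditions: activated MnO2 (15 equiv), EtOAc, rt; Celite, washing with EtOAc/MeOH/AcOH
Reagents that add atoms: none
Why: MnO2 oxidation, selective for benzylic alcohols and stopping at the aldehyde; the other benzylic position is an ether without free OH, and the C2' hydroxyl is meta to the carbinol so no quinone methide can form.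

Compound list
1 | methyl 2,6-dihydroxybenzoate | COC(=O)c1c(O)cccc1O | starting material
2 | 3-methylbutanoyl chloride | CC(C)CC(=O)Cl | starting material
3 | methyl 2,6-dihydroxy-3-(3-methylbutanoyl)benzoate | COC(=O)c1c(O)ccc(C(=O)CC(C)C)c1O | intermediate
4 | methyl bromoacetate | COC(=O)CBr | starting material
5 | methyl 2-hydroxy-6-(2-methoxy-2-oxoethoxy)-3-(3-methylbutanoyl)benzoate | COC(=O)c1c(O)c(C(=O)CC(C)C)ccc1OCC(=O)OC | intermediate
6 | methyl 2-methoxy-6-(2-methoxy-2-oxoethoxy)-3-(3-methylbutanoyl)benzoate | COc1c(C(=O)CC(C)C)ccc(OCC(=O)OC)c1C(=O)OC | intermediate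
7 | methyl 3-[(1R)-1-hydroxy-3-methylbutyl]-2-methoxy-6-(2-methoxy-2-oxoethoxy)benzoate | COc1c([C@@H](CC(C)C)O)ccc(OCC(=O)OC)c1C(=O)OC | intermediate
8 | methyl 2-methoxy-3-[(1R)-1-methoxy-3-methylbutyl]-6-(2-methoxy-2-oxoethoxy)benzoate | COc1c([C@@H](CC(C)C)OC)ccc(OCC(=O)OC)c1C(=O)OC | intermediate
9 | 6-(carboxymethoxy)-2-methoxy-3-[(1R)-1-methoxy-3-methylbutyl]benzoic acid | COc1c([C@@H](CC(C)C)OC)ccc(OCC(=O)O)c1C(=O)O | intermediate
10 | trilithium salt of 9 (lithium benzoate plus dilithium enediolate) | COc1c([C@@H](CC(C)C)OC)ccc(OC=C([O-])[O-])c1C(=O)[O-].[Li+].[Li+].[Li+] | intermediate (not isolated)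
11 | trimethylsilyl 6-{[2,2-bis(trimethylsilyloxy)ethenyl]oxy}-2-methoxy-3-[(1R)-1-methoxy-3-methylbutyl]benzoate | COc1c([C@@H](CC(C)C)OC)ccc(OC=C(O[Si](C)(C)C)O[Si](C)(C)C)c1C(=O)O[Si](C)(C)C | intermediate
12 | ethyl 3-methylbut-2-enoate | CCOC(=O)C=C(C)C | starting material
13 | diethyl oxalate | CCOC(=O)C(=O)OCC | starting material
14 | potassium enolate of diethyl 4-methyl-2-oxohex-4-enedioate (alkene geometry not defined, equilibrates in step 9) | CCOC(=O)C([O-])=CC(C)=CC(=O)OCC.[K+] | intermediate
15 | 4-methyl-2-oxo-2H-pyran-6-carboxylic acid | CC1=CC(=O)OC(C(=O)O)=C1 | intermediate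
16 | methyl 4-methyl-2-oxo-2H-pyran-6-carboxylate | COC(=O)C1=CC(C)=CC(=O)O1 | intermediate
17 | 2-oxabicyclo[2.2.2]oct-5-en-3-one cycloadduct of 11 and 16 (new sp3 centres undefined, mixture) | COc1c([C@@H](CC(C)C)OC)ccc(OC2C(O[Si](C)(C)C)(O[Si](C)(C)C)C3C(C)=CC2(C(=O)OC)OC3=O)c1C(=O)O[Si](C)(C)C | intermediate (not isolated)
18 | cyclohexa-1,3-diene after loss of CO2 (C1' undefined) | COc1c([C@@H](CC(C)C)OC)ccc(OC2C(C(=O)OC)=CC(C)=CC2(O[Si](C)(C)C)O[Si](C)(C)C)c1C(=O)O[Si](C)(C)C | intermediate (not isolated)
19 | trimethylsilyl ester and C2' trimethylsilyl ether of 20 | COc1c([C@@H](CC(C)C)OC)ccc(Oc2c(O[Si](C)(C)C)cc(C)cc2C(=O)OC)c1C(=O)O[Si](C)(C)C | intermediate (not isolated)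
20 | 6-[2-hydroxy-6-(methoxycarbonyl)-4-methylphenoxy]-2-methoxy-3-[(1R)-1-methoxy-3-methylbutyl]benzoic acid | COc1c([C@@H](CC(C)C)OC)ccc(Oc2c(O)cc(C)cc2C(=O)OC)c1C(=O)O | intermediate
21 | 6-[2-hydroxy-6-(hydroxymethyl)-4-methylphenoxy]-2-methoxy-3-[(1R)-1-methoxy-3-methylbutyl]benzoic acid | COc1c([C@@H](CC(C)C)OC)ccc(Oc2c(O)cc(C)cc2CO)c1C(=O)O | intermediate
22 | 6-(2-formyl-6-hydroxy-4-methylphenoxy)-2-methoxy-3-[(1R)-1-methoxy-3-methylbutyl]benzoic acid | COc1c([C@@H](CC(C)C)OC)ccc(Oc2c(O)cc(C)cc2C=O)c1C(=O)O | target

Total step count: 13 (ring-A line 7, pyrone line 3, union 1, endgame 2). Longest linear sequence: 10 (steps 1–7, 11, 12, 13).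

Steps most likely to fail

1. Step 11.
- What may go wrong: bond formation in the reverse orientation, because the C6 ester opposes the lactone carbonyl. Silyl transfer after the first C–C bond (a Mukaiyama–Michael course) may replace ring closure. The ketene acetal may be protodesilylated or rearrange thermally before a hindered cycloaddition takes place.
- Fallback: classical ether formation instead of ring synthesis. It sets out from 8 and comes back at 21.
- The carboxymethyl group of 8 is removed by reductive α-deoxygenation of the α-aryloxy ester (SmI2, HMPA, THF, MeOH, rt). This gives methyl 6-hydroxy-2-methoxy-3-[(1R)-1-methoxy-3-methylbutyl]benzoate F1.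
- SNAr of its phenoxide on 3-bromo-2-fluoro-5-methylbenzaldehyde (Cc1cc(Br)c(F)c(C=O)c1; Cs2CO3, DMF, 90–110 °C; fluoride activated by the ortho formyl group) gives methyl 6-(2-bromo-6-formyl-4-methylphenoxy)-2-methoxy-3-[(1R)-1-methoxy-3-methylbutyl]benzoate F2.
- NaBH4 (MeOH, 0 °C) takes the aldehyde out of the way of hot base as methyl 6-[2-bromo-6-(hydroxymethyl)-4-methylphenoxy]-2-methoxy-3-[(1R)-1-methoxy-3-methylbutyl]benzoate F3.
- Copper-catalysed hydroxylation (CuI, 8-hydroxyquinoline, KOH, DMSO/H2O, 100 °C) gives first methyl 6-[2-hydroxy-6-(hydroxymethyl)-4-methylphenoxy]-2-methoxy-3-[(1R)-1-methoxy-3-methylbutyl]benzoate F4.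
- Prolonged heating of F4 in this medium, which is that of step 6, saponifies it to 21, ready for step 13.

2. Step 7.
- What may go wrong: incomplete third deprotonation of an aggregated, poorly soluble polyanion, silylation on carbon instead of oxygen, and hydrolysis during handling of the crude product.
- Fallback: enolisation of a neutral silyl ester instead of a carboxylate. It sets out from 9 and comes back at 11.
- Diacid 9 is silylated without base (hexamethyldisilazane, cat. Me3SiCl, CH2Cl2, reflux; evaporation). This gives trimethylsilyl 2-methoxy-3-[(1R)-1-methoxy-3-methylbutyl]-6-[2-oxo-2-(trimethylsilyloxy)ethoxy]benzoate F5.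
- Only its much more acidic acetate CH2 is then deprotonated with LiN(SiMe3)2 (1.1 equiv) in the presence of Me3SiCl (internal quench, THF, −78 °C). The enolate is trapped before it can reach the hindered silyl benzoate, giving 11.

3. Step 5.
- What may go wrong: sluggish alkylation of a hindered secondary alcohol. If harsher reagents are used to force it, base-induced Dieckmann closure or ionisation of the activated benzylic C–O bond with loss of configuration may follow.
- Fallback: inverted order, so that a strong base becomes harmless. It sets out from 7 and comes back at 9.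
- Alcohol 7 is saponified first (KOH, DMSO/H2O, rt then 95 °C, N2; cold acidification to pH 3) to 6-(carboxymethoxy)-3-[(1R)-1-hydroxy-3-methylbutyl]-2-methoxybenzoic acid F6.
- Williamson methylation follows with NaH (3.5 equiv) and MeI in THF (0 °C to rt). Here the sodium carboxylates are not alkylated and cannot serve as Dieckmann partners, while the alkoxide is methylated with retention, giving 9.

Further compounds
F1 | step 11 | methyl 6-hydroxy-2-methoxy-3-[(1R)-1-methoxy-3-methylbutyl]benzoate | COc1c([C@@H](CC(C)C)OC)ccc(O)c1C(=O)OC
F2 | step 11 | methyl 6-(2-bromo-6-formyl-4-methylphenoxy)-2-methoxy-3-[(1R)-1-methoxy-3-methylbutyl]benzoate | COc1c([C@@H](CC(C)C)OC)ccc(Oc2c(Br)cc(C)cc2C=O)c1C(=O)OC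
F3 | step 11 | methyl 6-[2-bromo-6-(hydroxymethyl)-4-methylphenoxy]-2-methoxy-3-[(1R)-1-methoxy-3-methylbutyl]benzoate | COc1c([C@@H](CC(C)C)OC)ccc(Oc2c(Br)cc(C)cc2CO)c1C(=O)OC
F4 | step 11 | methyl 6-[2-hydroxy-6-(hydroxymethyl)-4-methylphenoxy]-2-methoxy-3-[(1R)-1-methoxy-3-methylbutyl]benzoate | COc1c([C@@H](CC(C)C)OC)ccc(Oc2c(O)cc(C)cc2CO)c1C(=O)OC
F5 | step 7 | trimethylsilyl 2-methoxy-3-[(1R)-1-methoxy-3-methylbutyl]-6-[2-oxo-2-(trimethylsilyloxy)ethoxy]benzoate | COc1c([C@@H](CC(C)C)OC)ccc(OCC(=O)O[Si](C)(C)C)c1C(=O)O[Si](C)(C)C
F6 | step 5 | 6-(carboxymethoxy)-3-[(1R)-1-hydroxy-3-methylbutyl]-2-methoxybenzoic acid | COc1c([C@@H](CC(C)C)O)ccc(OCC(=O)O)c1C(=O)O
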